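Compound numbers used throughout: 1 cis-cyclopent-4-ene-1,3-diol, 2 its silylene-bridged bicycle, 3 4-benzyloxy-3-methoxystyrene, 4 ring-opened styrenyl/vinyl dioxasilinane, 5 hept-1-ene, 6 styrenyl/heptenyl dioxasilinane, 7 saturated dioxasilinane, 8 diol, 9 diacetate benzyl ether, 10 target.

## The problem

The target 10 is (3R,5S)-1-(4-hydroxy-3-methoxyphenyl)dodecane-3,5-diyl diacetate: an unbranched C12 chain with a guaiacyl ring at C1 and a syn-1,3-diol diacetate at C3/C5 (syn follows from the descriptors, since both carbinols rank O > C4 > outer chain). There is no ring to close. The whole difficulty is the pair of stereocentres, which must be set relative to each other and in the absolute sense with no third stereo-element to lean on. The C3–C4–C5 triad is pseudo-meso: the two carbinol carbons differ only in the far ends of their arms (2-arylethyl against heptyl). The chain therefore offers no bias, and the absolute configuration is simply the decision which end of a meso triad receives the aryl arm. Routes that make the centres one after the other need two independent selectivities, and a leak in the first shows up as loss of enantiomeric purity.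

The feature that lets both be settled at once is the five-carbon segment C2–C3–C4–C5–C6 with both oxygens on one side. Joined C2 to C6, it is the carbocycle (ring A) of cis-cyclopent-4-ene-1,3-diol 1. In ring A, syn is simply cis, C3 and C5 are mirror images across the plane through C4, and C2/C6 are the two enantiotopic olefinic carbons.

The sensitive points are three. The phenol must end free beside two alkyl acetates, so it stays masked to the last step. A syn-1,3-diol monoacetate would undergo acyl migration, so both acetates go on together. The electron-rich arene and the transient allylic C–O bonds exclude oxidising or hydrogenolysing conditions at the wrong stage.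

## Retrosynthesis

**10 ⇒ 9 ⇒ 8 ⇒ 7 (C–O bonds only).** The O-benzyl bond of 9, the two acetyl C–O bonds (back to diol 8) and the two O–Si bonds of silylene 7 are cut. Hydrogenolysis as the last step is neutral and is the only operation carried out on the complete functional-group set. Acetylation at the stage of 8 meets a masked phenol and places both acetates at once. The silylene of 7 is not an added protecting group but the bridge inherited from the key step. The forward steps only have to be chemoselective; no stereocentre is involved.

**7 ⇒ 6 (retro-hydrogenation).** Unsaturation is introduced at C1=C2 and C6=C7. This makes both carbinol carbons allylic, so both arms become attachable by olefin metathesis, and the geometry of either double bond is irrelevant. The forward reaction must saturate two 1,2-disubstituted alkenes without cleaving allylic C–O bonds or the benzyl ether, and without double-bond migration toward C3 or C5.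

**6 ⇒ 4 + 5 (cut C6=C7).** A cross-metathesis disconnection removes the six-carbon tail as hept-1-ene 5 and leaves a vinyl group on 4. Against a cut at C5–C6 (epoxide opening) or C4–C5 (aldol), it leaves both stereocentres untouched. The forward reaction has to distinguish the terminal vinyl group of 4 from its internal styrenyl double bond.

**4 ⇒ 2 + 3 (key: cut C1=C2, join C2=C6).** This is the retron of a ring-opening cross-metathesis. The styrenyl carbon C1 is removed with styrene 3 and ring A is re-formed, giving the meso bicycle 2. Both stereocentres already exist in 2 as bridgeheads with a fixed cis relation. One catalytic event then decides which enantiotopic olefinic carbon carries the aryl arm, and so fixes C3 and C5 together. The precursors are an achiral C5 bicycle and a commercial styrene, while the product holds the aryl arm, both centres and a handle for the second arm. The forward reaction needs a chiral alkylidene that differentiates the two ends of the ring alkene, enough strain to open a cyclopentene, and a product that does not close back.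

**2 ⇒ 1 (cut two O–Si bonds).** The di-tert-butylsilylene bridge answers the last two demands. An unbridged derivative of 1 has too little strain for ring opening, and its opened products would re-close readily. Spanning O3 and O5 forces ring A into a strained 2,4-dioxa-3-silabicyclo[3.2.1]octene, a ring system already known to undergo ring-opening metathesis in polymerisation. After opening, the same bridge is a relaxed chair dioxasilinane that protects the diol through steps 2–4. Meso symmetry is kept, and 1 is commercial.

## Roads not taken

Alternative 1: Cut C4–C5 (aldol) and the C3–H bond (carbonyl reduction), the route most chemists would draw first. 4-(4-Benzyloxy-3-methoxyphenyl)butan-2-one A1 would be enolised on the methyl side as a chiral diisopinocampheylboron enolate and added to octanal A2. This gives (S)-1-(4-benzyloxy-3-methoxyphenyl)-5-hydroxydodecan-3-one A3, the O-benzyl ether of [8]-gingerol. A chelation-controlled syn reduction (Narasaka–Prasad, Et2BOMe/NaBH4) would then lead to 8. The step count is similar, but the two centres come from two unrelated events. The first is an acetate-type aldol of an α-unsubstituted methyl ketone with an unbranched aldehyde, where reagent control is moderate and a stoichiometric chiral boron reagent is needed. The second is a 1,3-induction that inherits every fault of the first. A3 also dehydrates and undergoes retro-aldol cleavage easily. In the chosen plan the relative configuration is a property of ring A and cannot erode, and the absolute configuration comes from one catalytic step.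

Alternative 2: Buy both centres and cut C1=C2 (Wittig) and C6–C7 (decarboxylative alkyl–alkyl coupling). The commercial statin side-chain acetonide tert-butyl 2-[(4R,6S)-6-(hydroxymethyl)-2,2-dimethyl-1,3-dioxan-4-yl]acetate A4 maps correctly, with its hydroxymethyl end as C2 and its acetate end as C6. Oxidation, Wittig olefination with the arylmethyl ylide, hydrogenation and ester cleavage would give 2-[(4R,6R)-6-[2-(4-benzyloxy-3-methoxyphenyl)ethyl]-2,2-dimethyl-1,3-dioxan-4-yl]acetic acid A5. The forward key step would join A5 to a hexyl partner, either by anodic Kolbe cross-coupling or by nickel-catalysed coupling of its redox-active ester. The stereochemistry is secure, but each terminus needs its own oxidation-state change and C–C coupling, and a tert-butyl ester must be cleaved beside an acetonide. That comes to about nine steps to 10. The dialkoxyarene is also oxidised below the potential of a Kolbe electrolysis, so the electrochemical version is not defensible once the arene is present. The chosen plan attaches both arms with one reaction type and no oxidation-state changes.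

Alternative 3: Cut both carbinol C–H bonds, i.e. double reduction of 1-(4-benzyloxy-3-methoxyphenyl)dodecane-3,5-dione A6. A6 is available by a Claisen condensation that copies the polyketide assembly of the gingerols. The forward key step would be an asymmetric hydrogenation with RuCl2[(R)-BINAP]. A single chiral catalyst imposes the same facial sense on both carbonyl groups, which in this pseudo-meso array gives the anti diol (3R,5R)-1-(4-benzyloxy-3-methoxyphenyl)dodecane-3,5-diol A7, not 8. A syn outcome would need catalyst control at one ketone and substrate control at the other. Because the two carbonyls of A6 are nearly indistinguishable, the first reduction would occur at both, and each regioisomer leads to the opposite enantiomer of the syn diol. The pseudo-symmetry that defeats this plan is exactly what the chosen plan exploits.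

Key step: step 2

Assumption: which antipode of the biphenolate ligand delivers 4 and not its mirror image cannot be derived from the structure alone; it is fixed by the first run, and the route is written for the ligand that gives 4.

## Route

Step 1
Reactants: 1 (1R,3S)-cyclopent-4-ene-1,3-diol (cis, meso)
Product: 2 (1R,5S)-3,3-di-tert-butyl-2,4-dioxa-3-silabicyclo[3.2.1]oct-6-ene (meso)
Conditions: tBu2Si(OTf)2 (1.1 equiv), 2,6-lutidine, DMF, 0 °C to rt
Reagents that add atoms: di-tert-butylsilyl bis(trifluoromethanesulfonate), CC(C)(C)[Si](OS(=O)(=O)C(F)(F)F)(OS(=O)(=O)C(F)(F)F)C(C)(C)C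
Why: Silylene formation across a cis-1,3-diol with the bis-triflate; only the cis diol can span the bridge (as the diaxial envelope of ring A), which gives the strained bicycle. No stereocentre is touched and the mirror plane through C4 and Si is kept.

Step 2
Reactants: 2 (1R,5S)-3,3-di-tert-butyl-2,4-dioxa-3-silabicyclo[3.2.1]oct-6-ene; 3 4-benzyloxy-3-methoxystyrene
Product: 4 (4S,6R)-4-[(E)-2-(4-benzyloxy-3-methoxyphenyl)ethenyl]-2,2-di-tert-butyl-6-ethenyl-1,3,2-dioxasilinane (S at the carbon bearing the arylethenyl group, R at the carbon bearing the vinyl group)
Conditions: Mo(N-2,6-iPr2C6H3)(CHCMe2Ph)[3,3'-di-tert-butyl-5,5',6,6'-tetramethylbiphenyl-2,2'-diolate] (5 mol %, whichever enantiomer leads to 4), 3 (2 equiv), C6H6, 22 °C, N2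
Reagents that add atoms: none
Why: Asymmetric ring-opening cross-metathesis of a meso bicyclic alkene with a styrene; the closest known reaction type is the chiral molybdenum- or ruthenium-alkylidene ring-opening/cross-metathesis of meso norbornenes and 8-oxabicyclo[3.2.1]oct-6-enes with styrenes. The neophylidene is first exchanged with 3 to the benzylidene, which adds in a [2+2] sense to the strained ring A alkene (C2=C6 in target numbering) from the face of the one-carbon bridge; cycloreversion of the molybdacyclobutane sets ArCH=C2 and leaves Mo=C6, which a second molecule of 3 caps as the vinyl group while regenerating the benzylidene. No ring is closed: the carbocycle is opened and the bicycle relaxes to a chair 1,3,2-dioxasilinane with both alkenyl arms equatorial, which drives the step and prevents the product from closing back. No new sp3 centre is formed; the cis relation of the C3–O and C5–O bonds is inherited from ring A of 1, and the step converts the two mirror-related bridgeheads into an (S)- and an (R)-centre by deciding which olefinic carbon receives the benzylidene carbon. That choice is made in the metallacyclobutane-forming step by the axially chiral biphenolate together with the bulky arylimido ligand, which are expected to leave only one orientation open for the approaching bicycle. The step needs (a) selection between the enantiotopic alkene ends, helped by the rigid bicycle offering a single accessible face; (b) capture of the ring-opened alkylidene by 3 before it attacks a second bicycle, secured by the excess of 3; and (c) no second cross-metathesis at the new vinyl group, favoured by its hindered allylic, ring-bound position and by stopping at full conversion of 2. The geometry of the new styrenyl double bond (E expected) is irrelevant because step 4 saturates it.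

Step 3
Reactants: 4 (4S,6R)-4-[(E)-2-(4-benzyloxy-3-methoxyphenyl)ethenyl]-2,2-di-tert-butyl-6-ethenyl-1,3,2-dioxasilinane; 5 hept-1-ene
Product: 6 (4S,6R)-4-[(E)-2-(4-benzyloxy-3-methoxyphenyl)ethenyl]-2,2-di-tert-butyl-6-(hept-1-en-1-yl)-1,3,2-dioxasilinane (E/Z mixture at the heptenyl double bond expected)
Conditions: RuCl2(H2IMes)(=CH-C6H4-2-OiPr) (second-generation Hoveyda–Grubbs catalyst, H2IMes = 1,3-dimesityl-4,5-dihydroimidazol-2-ylidene; 5 mol %), 5 (5 equiv), CH2Cl2, 40 °C
Reagents that add atoms: none
Why: Cross-metathesis of a monosubstituted allylic-ether olefin, which homodimerises slowly, with an excess of a fast-reacting terminal alkene, driven by loss of ethene. The 1,2-disubstituted, conjugated styrenyl alkene engages the ruthenium alkylidene far more slowly, re-closure to the bicycle is uphill, and the E/Z ratio at C6=C7 is of no consequence.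

Step 4
Reactants: 6 (4S,6R)-4-[(E)-2-(4-benzyloxy-3-methoxyphenyl)ethenyl]-2,2-di-tert-butyl-6-(hept-1-en-1-yl)-1,3,2-dioxasilinane
Product: 7 (4R,6S)-4-[2-(4-benzyloxy-3-methoxyphenyl)ethyl]-2,2-di-tert-butyl-6-heptyl-1,3,2-dioxasilinane
Conditions: H2 (1 atm), 5% Rh/Al2O3, EtOAc, rt
Reagents that add atoms: none
Why: Heterogeneous hydrogenation of two 1,2-disubstituted alkenes; rhodium on alumina at 1 atm saturates alkenes with little hydrogenolysis of allylic or benzylic C–O bonds and little of the double-bond migration typical of palladium, so the benzyl ether, the silylene and both carbinol centres should be kept. Both alkene isomers converge on one compound; the descriptors change only because the CIP priorities change.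

Step 5
Reactants: 7 (4R,6S)-4-[2-(4-benzyloxy-3-methoxyphenyl)ethyl]-2,2-di-tert-butyl-6-heptyl-1,3,2-dioxasilinane
Product: 8 (3R,5S)-1-(4-benzyloxy-3-methoxyphenyl)dodecane-3,5-diol
Conditions: HF·pyridine, THF/pyridine, 0 °C to rt
Reagents that add atoms: none
Why: Fluoride-mediated cleavage of the di-tert-butylsilylene, driven by Si–F bond formation under buffered, non-basic conditions. The aryl benzyl and methyl ethers are inert and no stereocentre is involved.

Step 6
Reactants: 8 (3R,5S)-1-(4-benzyloxy-3-methoxyphenyl)dodecane-3,5-diol
Product: 9 (3R,5S)-1-(4-benzyloxy-3-methoxyphenyl)dodecane-3,5-diyl diacetate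
Conditions: Ac2O, pyridine, DMAP (cat.), CH2Cl2, rt
Reagents that add atoms: acetic anhydride, CC(=O)OC(C)=O
Why: DMAP-catalysed acylation of both secondary alcohols in one operation, so that no monoacetate prone to 1,3-acyl migration is isolated. The phenol is still benzyl-masked and cannot be acetylated.

Step 7
Reactants: 9 (3R,5S)-1-(4-benzyloxy-3-methoxyphenyl)dodecane-3,5-diyl diacetate
Product: 10 (3R,5S)-1-(4-hydroxy-3-methoxyphenyl)dodecane-3,5-diyl diacetate
Conditions: H2 (1 atm), 10% Pd/C, EtOAc, rt
Reagents that add atoms: none
Why: Hydrogenolysis of the aryl benzyl ether on palladium. The secondary alkyl acetates are neither benzylic nor allylic at this stage and are not cleaved, and the neutral medium avoids acyl transfer to the liberated phenol.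

## Compound list

1 | (1R,3S)-cyclopent-4-ene-1,3-diol (cis, meso) | O[C@@H]1C[C@H](O)C=C1 | starting material
2 | (1R,5S)-3,3-di-tert-butyl-2,4-dioxa-3-silabicyclo[3.2.1]oct-6-ene (meso) | CC(C)(C)[Si]1(C(C)(C)C)O[C@@H]2C[C@H](O1)C=C2 | intermediate
3 | 4-benzyloxy-3-methoxystyrene (1-benzyloxy-4-ethenyl-2-methoxybenzene) | C=Cc1ccc(OCc2ccccc2)c(OC)c1 | starting material
4 | (4S,6R)-4-[(E)-2-(4-benzyloxy-3-methoxyphenyl)ethenyl]-2,2-di-tert-butyl-6-ethenyl-1,3,2-dioxasilinane | C=C[C@@H](C[C@@H](/C=C/c1ccc(OCc2ccccc2)c(OC)c1)O[Si]1(C(C)(C)C)C(C)(C)C)O1 | intermediate
5 | hept-1-ene | CCCCCC=C | starting material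
6 | (4S,6R)-4-[(E)-2-(4-benzyloxy-3-methoxyphenyl)ethenyl]-2,2-di-tert-butyl-6-(hept-1-en-1-yl)-1,3,2-dioxasilinane (E isomer at the heptenyl bond written) | CCCCC/C=C/[C@@H](C[C@@H](/C=C/c1ccc(OCc2ccccc2)c(OC)c1)O[Si]1(C(C)(C)C)C(C)(C)C)O1 | intermediate
7 | (4R,6S)-4-[2-(4-benzyloxy-3-methoxyphenyl)ethyl]-2,2-di-tert-butyl-6-heptyl-1,3,2-dioxasilinane | CCCCCCC[C@@H](C[C@@H](CCc1ccc(OCc2ccccc2)c(OC)c1)O[Si]1(C(C)(C)C)C(C)(C)C)O1 | intermediate
8 | (3R,5S)-1-(4-benzyloxy-3-methoxyphenyl)dodecane-3,5-diol | CCCCCCC[C@@H](C[C@@H](CCc1ccc(OCc2ccccc2)c(OC)c1)O)O | intermediate
9 | (3R,5S)-1-(4-benzyloxy-3-methoxyphenyl)dodecane-3,5-diyl diacetate | CCCCCCC[C@@H](C[C@@H](CCc1ccc(OCc2ccccc2)c(OC)c1)OC(C)=O)OC(C)=O | intermediate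
10 | (3R,5S)-1-(4-hydroxy-3-methoxyphenyl)dodecane-3,5-diyl diacetate | CCCCCCC[C@@H](C[C@@H](CCc1ccc(O)c(OC)c1)OC(C)=O)OC(C)=O | target

## Step count and least certain steps

Total: 7 steps. Longest linear sequence: 7 steps (1 to 10); 3 and 5 are purchased.

**Step 2 (key step).** Three things are most likely to go wrong. The catalyst may differentiate the enantiotopic alkene ends poorly, giving low enantiomeric purity, because this bridged ring has not been matched to the chiral ligand. Ring-opening oligomerisation may outrun capture by 3. A second cross-metathesis at the new vinyl group may give the achiral bis-styrenyl compound.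

The fallback replaces desymmetrisation by resolution and sets out from 2. Ring-opening cross-metathesis of 2 with 3 under the achiral RuCl2(H2IMes)(=CH-C6H4-2-OiPr) would give 4 together with its mirror image (4R,6S)-4-[(E)-2-(4-benzyloxy-3-methoxyphenyl)ethenyl]-2,2-di-tert-butyl-6-ethenyl-1,3,2-dioxasilinane F1. HF·pyridine would release from this pair (1E,3S,5R)-1-(4-benzyloxy-3-methoxyphenyl)hepta-1,6-diene-3,5-diol F2 (from 4) and its enantiomer (1E,3R,5S)-1-(4-benzyloxy-3-methoxyphenyl)hepta-1,6-diene-3,5-diol F3 (from F1). Lipase-catalysed acylation (Burkholderia cepacia lipase, vinyl acetate, tert-butyl methyl ether) is highly enantiomer-selective for 1-alken-3-ols. By the usual empirical size rule, with vinyl as the smaller group, the vinyl carbinol of F3 should be acetylated to (3S,5R,6E)-7-(4-benzyloxy-3-methoxyphenyl)-5-hydroxyhepta-1,6-dien-3-yl acetate F4, while F2 is recovered. F2 is re-bridged with tBu2Si(OTf)2/2,6-lutidine and comes back to the route at 4.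

**Step 3.** The likely failures are secondary metathesis at the styrenyl double bond, which would exchange the aryl arm for a second heptenyl arm, and slow turnover at the hindered allylic vinyl group while 5 merely homodimerises.

The fallback replaces metathesis by an sp3–sp3 coupling and sets out from 4. 9-BBN hydroborates the monosubstituted vinyl group selectively over the 1,2-disubstituted styrenyl alkene to give 9-{2-[(4S,6S)-6-[(E)-2-(4-benzyloxy-3-methoxyphenyl)ethenyl]-2,2-di-tert-butyl-1,3,2-dioxasilinan-4-yl]ethyl}-9-borabicyclo[3.3.1]nonane F5. B-alkyl Suzuki–Miyaura coupling with 1-bromopentane (Pd(OAc)2, PCy3, K3PO4·H2O, THF, rt) would give (4S,6S)-4-[(E)-2-(4-benzyloxy-3-methoxyphenyl)ethenyl]-2,2-di-tert-butyl-6-heptyl-1,3,2-dioxasilinane F6. Its remaining double bond is saturated under the conditions of step 4, which returns the material to the route at 7.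

**Step 4.** The likely failures are partial saturation of the electron-rich arenes on rhodium, some loss of the benzyl group, or double-bond migration toward C3/C5 before reduction, which would scramble a carbinol centre through an enol silyl ether.

The fallback changes the mode of reduction from metal-surface hydrogenation to concerted diimide transfer, which cannot hydrogenolyse C–O bonds, reduce arenes or migrate double bonds. It sets out from 6 and treats it with 2-nitrobenzenesulfonylhydrazide and Et3N in CH2Cl2 at rt (diimide generated in the flask), coming back to the route at 7 without any new compound.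

## Further compounds

F1 | step 2 | (4R,6S)-4-[(E)-2-(4-benzyloxy-3-methoxyphenyl)ethenyl]-2,2-di-tert-butyl-6-ethenyl-1,3,2-dioxasilinane (mirror image of 4) | C=C[C@H](C[C@H](/C=C/c1ccc(OCc2ccccc2)c(OC)c1)O[Si]1(C(C)(C)C)C(C)(C)C)O1
F2 | step 2 | (1E,3S,5R)-1-(4-benzyloxy-3-methoxyphenyl)hepta-1,6-diene-3,5-diol | C=C[C@@H](C[C@@H](/C=C/c1ccc(OCc2ccccc2)c(OC)c1)O)O
F3 | step 2 | (1E,3R,5S)-1-(4-benzyloxy-3-methoxyphenyl)hepta-1,6-diene-3,5-diol | C=C[C@H](C[C@H](/C=C/c1ccc(OCc2ccccc2)c(OC)c1)O)O
F4 | step 2 | (3S,5R,6E)-7-(4-benzyloxy-3-methoxyphenyl)-5-hydroxyhepta-1,6-dien-3-yl acetate | C=C[C@H](C[C@H](/C=C/c1ccc(OCc2ccccc2)c(OC)c1)O)OC(C)=O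
F5 | step 3 | 9-{2-[(4S,6S)-6-[(E)-2-(4-benzyloxy-3-methoxyphenyl)ethenyl]-2,2-di-tert-butyl-1,3,2-dioxasilinan-4-yl]ethyl}-9-borabicyclo[3.3.1]nonane | C1CC2CCCC(C1)B2CC[C@@H](C[C@@H](/C=C/c1ccc(OCc3ccccc3)c(OC)c1)O[Si]4(C(C)(C)C)C(C)(C)C)O4
F6 | step 3 | (4S,6S)-4-[(E)-2-(4-benzyloxy-3-methoxyphenyl)ethenyl]-2,2-di-tert-butyl-6-heptyl-1,3,2-dioxasilinane | CCCCCCC[C@@H](C[C@@H](/C=C/c1ccc(OCc2ccccc2)c(OC)c1)O[Si]1(C(C)(C)C)C(C)(C)C)O1
F0 | step 4 | none | none
A1 | alternative 1 | 4-(4-benzyloxy-3-methoxyphenyl)butan-2-one | CC(=O)CCc1ccc(OCc2ccccc2)c(OC)c1
A2 | alternative 1 | octanal | CCCCCCCC=O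
A3 | alternative 1 | (S)-1-(4-benzyloxy-3-methoxyphenyl)-5-hydroxydodecan-3-one | CCCCCCC[C@H](O)CC(=O)CCc1ccc(OCc2ccccc2)c(OC)c1
A4 | alternative 2 | tert-butyl 2-[(4R,6S)-6-(hydroxymethyl)-2,2-dimethyl-1,3-dioxan-4-yl]acetate | CC(C)(C)OC(=O)C[C@@H](C[C@@H](CO)OC1(C)C)O1
A5 | alternative 2 | 2-[(4R,6R)-6-[2-(4-benzyloxy-3-methoxyphenyl)ethyl]-2,2-dimethyl-1,3-dioxan-4-yl]acetic acid | OC(=O)C[C@@H](C[C@@H](CCc1ccc(OCc2ccccc2)c(OC)c1)OC1(C)C)O1
A6 | alternative 3 | 1-(4-benzyloxy-3-methoxyphenyl)dodecane-3,5-dione | CCCCCCCC(=O)CC(=O)CCc1ccc(OCc2ccccc2)c(OC)c1
A7 | alternative 3 | (3R,5R)-1-(4-benzyloxy-3-methoxyphenyl)dodecane-3,5-diol | CCCCCCC[C@H](C[C@@H](CCc1ccc(OCc2ccccc2)c(OC)c1)O)O
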